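## Retrosynthetic overview

1. The seven-membered ring is closed last: acid-triggered Friedel–Crafts attack of one of two homotopic 3,5-dioxygenated aryl rings on a protonated stilbene arm of a C2-symmetric bis(trans-2,3-diaryl-dihydrobenzofuran), merged with global O-demethylation.
2. Both dihydrobenzofuran rings are closed together (C7–O, SN1, trans) from a bis(1,2,2-triarylethanol) made by twofold dynamic-kinetic transfer hydrogenation of a bis(α,α-diaryl ketone); this sets both C8 centres.
3. Key disconnection: both C7–C8 bonds come from a twofold carbene-catalysed addition of the acyl-anion (Breslow) form of 4-methoxybenzaldehyde to aryl-substituted o-quinone methides released by fluoride from one central ring.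
4. The o-quinone-methide precursor comes from a 2,6-dilithiated 3,5-bis(silyloxy)stilbene and 3,5-dimethoxybenzaldehyde; the stilbene comes from a Horner–Wadsworth–Emmons reaction of 2,6-dibromo-3,5-bis(silyloxy)benzaldehyde.
5. Ring order: central benzene (bought) → two dihydrobenzofurans at once → seven-membered carbocycle.

Assumption: the SMILES is read as (7aR,8aR,7bR,8bR,7cR), i.e. both 2,3-diaryl-dihydrobenzofurans trans and H-7c trans to H-8b. C7 is the O-bearing benzylic carbon (in unit c the carbon bearing the 2,4-dihydroxyphenyl group), C8 the adjacent carbon; a and b are the two dihydrobenzofuran units, c the CH2–CH(aryl) unit.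

## Route

Step 1
Reactants: 1 3,5-dihydroxybenzaldehyde
Product: 2 3,5-bis(triisopropylsilyloxy)benzaldehyde
Conditions: TIPSCl (2.3 equiv), imidazole, DMF, rt
Reagents that add atoms: chlorotriisopropylsilane, CC(C)[Si](Cl)(C(C)C)C(C)C
Why: Imidazole-promoted O-silylation of both phenols installs the fluoride-labile trigger needed for o-quinone methide release and the bulk that shields C4 in the next step.

Step 2
Reactants: 2 3,5-bis(triisopropylsilyloxy)benzaldehyde
Product: 3 2,6-dibromo-3,5-bis(triisopropylsilyloxy)benzaldehyde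
Conditions: NBS (2.2 equiv), DMF, 0 °C → rt
Reagents that add atoms: N-bromosuccinimide, O=C1CCC(=O)N1Br
Why: Electrophilic aromatic bromination occurs twice para to a silyloxy group (C2 and C6), as in the known 2,6-dibromination of 3,5-dialkoxybenzaldehydes, while the position between the two bulky OTIPS groups is shielded.

Step 3
Reactants: 4 2,4-dimethoxybenzyl alcohol
Product: 6 diethyl (2,4-dimethoxybenzyl)phosphonate, via 2,4-dimethoxybenzyl bromide 5 (not isolated)
Conditions: PBr3 (0.4 equiv), Et2O, 0 °C; then P(OEt)3, 90 °C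
Reagents that add atoms: triethyl phosphite, CCOP(OCC)OCC
Why: Alcohol-to-bromide conversion followed at once by Michaelis–Arbuzov reaction of the labile electron-rich benzylic bromide with triethyl phosphite.

Step 4
Reactants: 3 2,6-dibromo-3,5-bis(triisopropylsilyloxy)benzaldehyde, 6 diethyl (2,4-dimethoxybenzyl)phosphonate
Product: 7 (E)-1-[2,6-dibromo-3,5-bis(triisopropylsilyloxy)phenyl]-2-(2,4-dimethoxyphenyl)ethene
Conditions: NaH (1.2 equiv), THF, 0 °C → rt
Reagents that add atoms: none
Why: Horner–Wadsworth–Emmons olefination of a non-enolisable aldehyde gives the (E)-stilbene, which carries the C8c–C7c arm as a masked benzylic cation through the following steps.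

Step 5
Reactants: 7 (E)-1-[2,6-dibromo-3,5-bis(triisopropylsilyloxy)phenyl]-2-(2,4-dimethoxyphenyl)ethene, 8 3,5-dimethoxybenzaldehyde
Product: 11 {2-[(E)-2-(2,4-dimethoxyphenyl)ethenyl]-4,6-bis(triisopropylsilyloxy)-1,3-phenylene}bis[(3,5-dimethoxyphenyl)methylene] diacetate (diastereomer mixture), via dilithiated stilbene 9 (not isolated), via dilithium dialkoxide 10 (not isolated)
Conditions: t-BuLi (4.4 equiv), THF, −78 °C; 8 (2.4 equiv), −78 °C; Ac2O (4 equiv), −78 → 0 °C
Reagents that add atoms: acetic anhydride, CC(=O)OC(C)=O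
Why: Twofold bromine–lithium exchange, 1,2-addition of the aryl dilithium to the aldehyde and in-flask O-acetylation (before silyl migration can occur) give the bis(o-silyloxybenzhydryl acetate), whose two uncontrolled carbinol centres are erased in step 6.

Step 6
Reactants: 11 bis-acetate from step 5, 12 4-methoxybenzaldehyde
Product: 16 2,2'-{2-[(E)-2-(2,4-dimethoxyphenyl)ethenyl]-4,6-dihydroxy-1,3-phenylene}bis[2-(3,5-dimethoxyphenyl)-1-(4-methoxyphenyl)ethan-1-one] (C8 epimer mixture), via first o-quinone methide 13 (not isolated), via mono-ketone phenol 14 (not isolated), via second o-quinone methide 15 (not isolated)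
Conditions: 12 (4 equiv), 3-ethyl-5-(2-hydroxyethyl)-4-methylthiazolium bromide (30 mol %), CsF (6 equiv), 18-crown-6, THF/MeCN, rt
Reagents that add atoms: none
Why: Fluoride removes a TIPS group, the phenoxide expels acetate to give an aryl-substituted o-quinone methide, and the Breslow intermediate of 4-methoxybenzaldehyde (an acyl anion equivalent) adds 1,4 to the methide carbon (carbene-catalysed nucleophilic acylation of o-quinone methides, a Stetter-type umpolung joining two electrophilic carbons); the sequence repeats on the other side, one at a time, because a bis(quinone methide) of this ring has no closed-shell structure, and the C8 centres need no control because they are epimerisable.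

Step 7
Reactants: 16 bis(α,α-diaryl ketone) bisphenol from step 6
Product: 18 (2R,3R,5R,6R)-4-[(E)-2-(2,4-dimethoxyphenyl)ethenyl]-3,5-bis(3,5-dimethoxyphenyl)-2,6-bis(4-methoxyphenyl)-2,3,5,6-tetrahydrobenzo[1,2-b:5,4-b']difuran, via tetraol 17 (not isolated)
Conditions: RuCl(p-cymene)[(R,R)-TsNCH(Ph)CH(Ph)NH2] (5 mol % per ketone), HCO2H/Et3N (1:1), CH2Cl2, 35 °C; then TFA, 0 °C
Reagents that add atoms: none
Why: Proposed new method: the C8–H of each α,α-diaryl ketone is acidic enough to epimerise quickly under Et3N while the (R,R)-Ru hydride delivers H to the ketone face that gives the (R)-carbinol (as for aryl alkyl ketones) and, of the two interconverting C8 epimers, reduces the Felkin–Anh-matched one (bulky central aryl anti to the incoming hydride), so both units converge on (7R,8R) and a mismatched event ends in a separable meso-type diastereomer; the closest known reaction type is the dynamic kinetic resolution of α-aryl ketones by Noyori-type asymmetric transfer hydrogenation with in-flask acid ring closure (2′-hydroxyisoflavanones to pterocarpans); TFA then ionises each C7–OH to a 4-methoxybenzylic cation that the ortho phenol traps (5-exo) to the thermodynamically favoured trans-2,3-diaryl-dihydrobenzofuran, so C7 is re-set from C8 and ends (R).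

Step 8
Reactants: 18 C2-symmetric bis-dihydrobenzofuran stilbene octamethyl ether from step 7
Product: 19 target CNP0154047.1 of (7aR,8aR,7bR,8bR,7cR) configuration
Conditions: BBr3 (20 equiv), CH2Cl2, −78 °C → rt; MeOH, then H2O
Reagents that add atoms: none
Why: BBr3 cleaves all eight methyl ethers and the HBr formed protonates the stilbene at the ring-bound carbon, giving the 2,4-dioxygenated benzylic cation at C7c, which is trapped in a seven-membered-ring-forming Friedel–Crafts alkylation by the ortho carbon of a neighbouring 3,5-dioxygenated ring (the two are homotopic by C2 symmetry) on the face anti to the C7b aryl group, setting C7c (R) with H-7c trans to H-8b (demethylation with concomitant stilbene hydroarylation, the ampelopsin B-type closure of viniferin-type stilbenes).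

## Compound list

1 | 3,5-dihydroxybenzaldehyde | O=Cc1cc(O)cc(O)c1 | starting material
2 | 3,5-bis(triisopropylsilyloxy)benzaldehyde | O=Cc1cc(O[Si](C(C)C)(C(C)C)C(C)C)cc(O[Si](C(C)C)(C(C)C)C(C)C)c1 | intermediate
3 | 2,6-dibromo-3,5-bis(triisopropylsilyloxy)benzaldehyde | O=Cc1c(Br)c(O[Si](C(C)C)(C(C)C)C(C)C)cc(O[Si](C(C)C)(C(C)C)C(C)C)c1Br | intermediate
4 | 2,4-dimethoxybenzyl alcohol | COc1ccc(CO)c(OC)c1 | starting material
5 | 2,4-dimethoxybenzyl bromide (not isolated) | COc1ccc(CBr)c(OC)c1 | intermediate
6 | diethyl (2,4-dimethoxybenzyl)phosphonate | CCOP(=O)(Cc1ccc(OC)cc1OC)OCC | intermediate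
7 | (E)-1-[2,6-dibromo-3,5-bis(triisopropylsilyloxy)phenyl]-2-(2,4-dimethoxyphenyl)ethene | COc1ccc(/C=C/c2c(Br)c(O[Si](C(C)C)(C(C)C)C(C)C)cc(O[Si](C(C)C)(C(C)C)C(C)C)c2Br)c(OC)c1 | intermediate
8 | 3,5-dimethoxybenzaldehyde | COc1cc(C=O)cc(OC)c1 | starting material
9 | dilithiated stilbene: 7 with both Br replaced by Li (not isolated) | COc1ccc(/C=C/c2c([Li])c(O[Si](C(C)C)(C(C)C)C(C)C)cc(O[Si](C(C)C)(C(C)C)C(C)C)c2[Li])c(OC)c1 | intermediate
10 | dilithium dialkoxide: each former C–Li carbon now bears CH(OLi)(3,5-dimethoxyphenyl), diastereomer mixture (not isolated) | COc1ccc(/C=C/c2c(C(O[Li])c3cc(OC)cc(OC)c3)c(O[Si](C(C)C)(C(C)C)C(C)C)cc(O[Si](C(C)C)(C(C)C)C(C)C)c2C(O[Li])c2cc(OC)cc(OC)c2)c(OC)c1 | intermediate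
11 | {2-[(E)-2-(2,4-dimethoxyphenyl)ethenyl]-4,6-bis(triisopropylsilyloxy)-1,3-phenylene}bis[(3,5-dimethoxyphenyl)methylene] diacetate, diastereomer mixture | COc1ccc(/C=C/c2c(C(OC(C)=O)c3cc(OC)cc(OC)c3)c(O[Si](C(C)C)(C(C)C)C(C)C)cc(O[Si](C(C)C)(C(C)C)C(C)C)c2C(OC(C)=O)c2cc(OC)cc(OC)c2)c(OC)c1 | intermediate
12 | 4-methoxybenzaldehyde | COc1ccc(C=O)cc1 | starting material
13 | first o-quinone methide: 11 after loss of one TIPS and the adjacent acetate, ring C=O with exocyclic =CH(3,5-dimethoxyphenyl), geometry undefined (not isolated) | COc1ccc(/C=C/C2=C(C(OC(C)=O)c3cc(OC)cc(OC)c3)C(O[Si](C(C)C)(C(C)C)C(C)C)=CC(=O)C2=Cc2cc(OC)cc(OC)c2)c(OC)c1 | intermediate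
14 | mono-ketone phenol: one arm CH(3,5-dimethoxyphenyl)C(=O)(4-methoxyphenyl) beside a free OH, other arm still CH(OAc)(3,5-dimethoxyphenyl) beside OTIPS (not isolated) | COc1ccc(/C=C/c2c(C(OC(C)=O)c3cc(OC)cc(OC)c3)c(O[Si](C(C)C)(C(C)C)C(C)C)cc(O)c2C(C(=O)c2ccc(OC)cc2)c2cc(OC)cc(OC)c2)c(OC)c1 | intermediate
15 | second o-quinone methide: 14 after loss of the remaining TIPS and acetate (not isolated) | COc1ccc(/C=C/C2=C(C(C(=O)c3ccc(OC)cc3)c3cc(OC)cc(OC)c3)C(O)=CC(=O)C2=Cc2cc(OC)cc(OC)c2)c(OC)c1 | intermediate
16 | 2,2'-{2-[(E)-2-(2,4-dimethoxyphenyl)ethenyl]-4,6-dihydroxy-1,3-phenylene}bis[2-(3,5-dimethoxyphenyl)-1-(4-methoxyphenyl)ethan-1-one], C8 epimer mixture | COc1ccc(/C=C/c2c(C(C(=O)c3ccc(OC)cc3)c3cc(OC)cc(OC)c3)c(O)cc(O)c2C(C(=O)c2ccc(OC)cc2)c2cc(OC)cc(OC)c2)c(OC)c1 | intermediate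
17 | (1R,1'R,2R,2'R)-2,2'-{2-[(E)-2-(2,4-dimethoxyphenyl)ethenyl]-4,6-dihydroxy-1,3-phenylene}bis[2-(3,5-dimethoxyphenyl)-1-(4-methoxyphenyl)ethan-1-ol] (not isolated) | COc1ccc(/C=C/c2c([C@@H](c3cc(OC)cc(OC)c3)[C@@H](O)c3ccc(OC)cc3)c(O)cc(O)c2[C@@H](c2cc(OC)cc(OC)c2)[C@@H](O)c2ccc(OC)cc2)c(OC)c1 | intermediate
18 | (2R,3R,5R,6R)-4-[(E)-2-(2,4-dimethoxyphenyl)ethenyl]-3,5-bis(3,5-dimethoxyphenyl)-2,6-bis(4-methoxyphenyl)-2,3,5,6-tetrahydrobenzo[1,2-b:5,4-b']difuran (both rings trans, C2-symmetric) | COc1ccc([C@@H]2Oc3cc4c([C@@H](c5cc(OC)cc(OC)c5)[C@H](c5ccc(OC)cc5)O4)c(/C=C/c5ccc(OC)cc5OC)c3[C@H]2c2cc(OC)cc(OC)c2)cc1 | intermediate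
19 | CNP0154047.1, (7aR,8aR,7bR,8bR,7cR) | Oc1ccc([C@@H]2Oc3cc4c5c(c3[C@H]2c2cc(O)cc(O)c2)C[C@H](c2ccc(O)cc2O)c2c(O)cc(O)cc2[C@H]5[C@H](c2ccc(O)cc2)O4)cc1 | target

## Step count and risks

Total steps: 8. Longest linear sequence: 7 (steps 1, 2, 4, 5, 6, 7, 8 from 3,5-dihydroxybenzaldehyde); step 3 is a one-step side branch.

The three steps most likely to fail are 6, 7 and 8.

**Step 6.** The twofold acylation builds two very congested triaryl-substituted carbons next to the styryl arm. The o-quinone methides may instead be consumed by phenoxide O-addition or oligomerisation, and the electron-rich aldehyde forms its Breslow intermediate slowly. The fallback sets out from 11 and comes back at 16, using a stoichiometric masked acyl anion in place of the carbene cycle. 4-Methoxybenzaldehyde 12 is condensed with propane-1,3-dithiol (BF3·OEt2) to 2-(4-methoxyphenyl)-1,3-dithiane F1, which is lithiated (n-BuLi) and silylated (TMSCl) to 2-(4-methoxyphenyl)-2-(trimethylsilyl)-1,3-dithiane F2. CsF with 18-crown-6 in DMF then unmasks both the dithianyl carbanion from F2 and the o-quinone methides from 11, giving the bis-dithiane bisphenol F3. Alkylative hydrolysis (MeI, CaCO3, aqueous MeCN) releases the two ketones and gives 16.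

**Step 7.** The ketones are hindered and electron-rich, so transfer hydrogenation may be slow. The selection between the C8 epimers is not established for 1,2,2-triarylethanones, and acid could dehydrate the hydroxy-ketone to a benzofuran; the base-rich formate medium is chosen to suppress this. If the sense of C8 selection turns out opposite, the (S,S)-catalyst is used, since C7 is re-set in the ring closure. The fallback sets out from 16 and comes back at 18 by resolution instead of asymmetric catalysis. NaBH4 in THF/MeOH gives the tetraol as a stereoisomer mixture F4, and TFA closes both rings trans to give the bis-dihydrobenzofuran as a racemic C2 pair plus its meso isomer F5. The meso isomer is removed on silica and the enantiomers are separated by preparative HPLC on a cellulose tris(3,5-dimethylphenylcarbamate) phase to give 18.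

**Step 8.** Under strong acid the freed 4-hydroxyphenyl dihydrobenzofurans can reopen to quinone methides and be captured by the stilbene to give an indane (ampelopsin D-type) skeleton instead of the cycloheptane, and eight demethylations must go to completion. The fallback sets out from 18 and comes back at 19 by taking the ring closure out of the deprotection. Catalytic TfOH in CH2Cl2 at 0 °C cyclises the stilbene at the methyl-ether stage, where the 4-methoxyphenyl dihydrobenzofurans cannot open to quinone methides, giving the octa-O-methyl ether of the target F6. This is then demethylated with BBr3 at −78 → 0 °C to 19.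

## Further compounds

F1 | step 6 | 2-(4-methoxyphenyl)-1,3-dithiane | COc1ccc(C2SCCCS2)cc1
F2 | step 6 | 2-(4-methoxyphenyl)-2-(trimethylsilyl)-1,3-dithiane | COc1ccc(C2([Si](C)(C)C)SCCCS2)cc1
F3 | step 6 | bis-dithiane bisphenol: 16 with each C=O replaced by a 1,3-dithiane-2,2-diyl group, diastereomer mixture | COc1ccc(/C=C/c2c(C(c3cc(OC)cc(OC)c3)C3(c4ccc(OC)cc4)SCCCS3)c(O)cc(O)c2C(c2cc(OC)cc(OC)c2)C2(c3ccc(OC)cc3)SCCCS2)c(OC)c1
F4 | step 7 | tetraol of constitution 17 as a stereoisomer mixture | COc1ccc(/C=C/c2c(C(c3cc(OC)cc(OC)c3)C(O)c3ccc(OC)cc3)c(O)cc(O)c2C(c2cc(OC)cc(OC)c2)C(O)c2ccc(OC)cc2)c(OC)c1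
F5 | step 7 | trans,trans-bis-dihydrobenzofuran of constitution 18 as racemic C2 pair plus meso isomer | COc1ccc(C2Oc3cc4c(C(c5cc(OC)cc(OC)c5)C(c5ccc(OC)cc5)O4)c(/C=C/c5ccc(OC)cc5OC)c3C2c2cc(OC)cc(OC)c2)cc1
F6 | step 8 | octa-O-methyl ether of the target, (7aR,8aR,7bR,8bR,7cR) | COc1ccc([C@@H]2Oc3cc4c5c(c3[C@H]2c2cc(OC)cc(OC)c2)C[C@H](c2ccc(OC)cc2OC)c2c(OC)cc(OC)cc2[C@H]5[C@H](c2ccc(OC)cc2)O4)cc1
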